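**Plan**
Cuts: the C3 lactol is traced back through its (R)-acetate to the racemic lactol. The lactone bond O2–C1 is opened to a C1 methyl ester plus a C3 dimethyl acetal. The benzylic O–CH2 ester link between rings A and B, the C6–CH2 bond, and finally C7a–C3a and C4–C5 of ring B are then cut.
Feature (isobenzofuranone numbering: C1 lactone carbonyl, O2, C3 lactol carbon, C3a, C4–H, C5–OMe, C6–CH2O, C7–OH, C7a): ring B is a beta-resorcylate. The string C1–C7a–C7–C6–C5 carries oxygen on C1, C7 and C5 just as a 3-oxopentanedioate does, and C3–C3a–C4 is the three-carbon chain of pyruvaldehyde with C3 at the aldehyde level.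
Forward order: benzene ring B is made first from two acyclic pieces, C5–OH is methylated and C6 is hydroxymethylated. Ring A (a purchased benzoate, O-methylated and saponified) is joined through the benzylic ester, and the five-membered lactol ring closes last.
Stereochemistry: C3 is the only stereocentre. Its lability by ring–chain tautomerism feeds a lipase dynamic kinetic acetylation that fixes (R), and the same lipase then removes the acetyl group at the acyl carbon without touching the C3–O bond.

Key step: step 1

Assumption: in cold, neutral, weakly polar media and as a solid, the 3-hydroxyphthalide form of the target opens to the formyl acid slowly enough for the (R)-enantiomer (priorities O2 > OH > C3a > H) to be isolated. Acid, base and warming are therefore excluded in and after step 9.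

Step 1
Reactants: 1 dimethyl 3-oxopentanedioate; 2 1,1-dimethoxypropan-2-one
Product: 4 methyl 2-(dimethoxymethyl)-4,6-dihydroxybenzoate, via alkylidene keto diester 3 (not isolated)
Conditions: TiCl4, pyridine, THF, 0 °C to rt (2 in slight excess); aqueous wash, crude 3; NaOMe, MeOH, 65 °C; aq NaH2PO4 quench
Reagents that add atoms: none
Why: Proposed new method: TiCl4 should bind the ketone oxygen and one acetal oxygen of 2 in a five-membered chelate while pyridine converts 1 into its titanium enolate, so that C7a adds to C3a and water is lost (Knoevenagel condensation under TiCl4–pyridine, known for ketones and beta-keto esters) to give 3, whose alkene isomers interconvert through the dienolate. In NaOMe–MeOH the minor anion deprotonated at the allylic methyl C4, a vinylogous enolate spread over the C7 ketone and the C1 ester, attacks the distal ester carbon C5 in a 6-(enolendo)-exo-trig Dieckmann closure of ring B, and loss of methoxide followed by enolisation gives the resorcinolate, an irreversible sink behind reversible steps. The closest known reaction type is the alkoxide-induced self-condensation of dialkyl 3-oxopentanedioates to resorcylates, where the same two bonds form but the acylated carbon bears an ester; the new element is a crossed ketone partner whose acylated carbon is a plain allylic methyl, supported by the known gamma-acylation of alkylidene dicarbonyl compounds (vinylogous Claisen condensation). No stereocentre is formed. The step needs crossed instead of self-condensation and single instead of double alkylidenation: the ketone of 1 is masked as its enolate under the titanium conditions and the alpha,alpha-dialkoxy ketone is the stronger electrophile, while the tetrasubstituted alkene crowds C7 and only a slight excess of 2 is used. Constitution is not in doubt, because 1 is symmetrical and C4 can reach only C5 through a six-membered transition state, which leaves C7–OH chelated to the C1 ester and C5–OH free.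

Step 2
Reactants: 4 methyl 2-(dimethoxymethyl)-4,6-dihydroxybenzoate
Product: 5 methyl 2-(dimethoxymethyl)-6-hydroxy-4-methoxybenzoate
Conditions: MeI (1.05 equiv), K2CO3, acetone, rt to 40 °C
Reagents that add atoms: iodomethane, CI
Why: Williamson O-methylation, in which the C7–OH is held in a hydrogen bond to the C1 ester carbonyl, so that one equivalent of MeI and a weak base should alkylate only the free and more acidic C5–OH, as is usual for 2,4-dihydroxybenzoates, while acetal and ester are inert to these conditions.

Step 3
Reactants: 5 methyl 2-(dimethoxymethyl)-6-hydroxy-4-methoxybenzoate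
Product: 7 methyl 6-(dimethoxymethyl)-2-hydroxy-3-(hydroxymethyl)-4-methoxybenzoate, via cyclic phenylboronate 6 (not isolated)
Conditions: PhB(OH)2, (CH2O)n, EtCO2H (cat.), toluene, reflux, Dean–Stark; NaHCO3 wash; propane-1,3-diol, THF, rt
Reagents that add atoms: paraformaldehyde (as formaldehyde), C=O; phenylboronic acid, OB(O)c1ccccc1 (its atoms stay only in 6)
Why: Boronic acid-templated ortho-hydroxymethylation of a phenol, in which the aryloxyboron species formed at C7–O delivers formaldehyde through a six-membered transition state to the only free ortho carbon C6 (also the most electron-rich site, between two oxygens), the product is trapped as boronate 6 so that diarylmethane formation is blocked, the weak acid under water-removing conditions should spare the acetal, and neutral diol exchange then frees 7.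

Step 4
Reactants: 8 methyl 2,4-dihydroxy-3,6-dimethylbenzoate
Product: 9 methyl 2-hydroxy-4-methoxy-3,6-dimethylbenzoate
Conditions: MeI (1.05 equiv), K2CO3, acetone, 40 °C
Reagents that add atoms: iodomethane, CI
Why: Williamson O-methylation that is selective for the 4-OH because the 2-OH is chelated to the ester carbonyl, the standard differentiation in this family of benzoates.

Step 5
Reactants: 9 methyl 2-hydroxy-4-methoxy-3,6-dimethylbenzoate
Product: 10 2-hydroxy-4-methoxy-3,6-dimethylbenzoic acid
Conditions: KOH, DMSO–H2O, 90 °C; then 1 M HCl, 0 °C
Reagents that add atoms: potassium hydroxide (oxygen of the carboxyl OH), [K+].[OH-]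
Why: Saponification of a di-ortho-substituted benzoate, which needs poorly solvated hydroxide in hot aqueous DMSO, leaves the aryl methyl ether untouched, and is finished by cold acidification so that the electron-rich acid does not decarboxylate.

Step 6
Reactants: 7 methyl 6-(dimethoxymethyl)-2-hydroxy-3-(hydroxymethyl)-4-methoxybenzoate; 10 2-hydroxy-4-methoxy-3,6-dimethylbenzoic acid
Product: 11 [4-(dimethoxymethyl)-2-hydroxy-6-methoxy-3-(methoxycarbonyl)phenyl]methyl 2-hydroxy-4-methoxy-3,6-dimethylbenzoate
Conditions: PPh3, DIAD, THF, 0 °C to rt
Reagents that add atoms: none
Why: Mitsunobu esterification, in which the bond is made by O-alkylation of the carboxylate at the activated benzylic carbon, so the shielded acyl carbon of 10 plays no part, the acid is far more acidic than the chelated phenols and is the only pronucleophile deprotonated, and a possible collapse of the oxyphosphonium salt to the ortho-quinone methide would lead to the same ester by carboxylate addition.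

Step 7
Reactants: 11 [4-(dimethoxymethyl)-2-hydroxy-6-methoxy-3-(methoxycarbonyl)phenyl]methyl 2-hydroxy-4-methoxy-3,6-dimethylbenzoate
Product: 13 racemic [3,7-dihydroxy-5-methoxy-1-oxo-1,3-dihydroisobenzofuran-6-yl]methyl 2-hydroxy-4-methoxy-3,6-dimethylbenzoate, via formyl ester 12 (not isolated)
Conditions: 1 M HCl (aq)–THF, 40 °C
Reagents that add atoms: water, O
Why: Acid-catalysed acetal hydrolysis followed by neighbouring-group lactonisation, in which the hydrate of the ortho-formyl group attacks the adjacent methyl ester in a 5-exo-trig closure and expels methanol to give the pseudo-acid form that 2-formylbenzoic acids prefer, while the hindered benzylic ester, whose ionisation is disfavoured by the para formyl or lactol carbon and the meta carbonyl, should survive dilute acid, and C3 arises racemic.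

Step 8
Reactants: 13 racemic [3,7-dihydroxy-5-methoxy-1-oxo-1,3-dihydroisobenzofuran-6-yl]methyl 2-hydroxy-4-methoxy-3,6-dimethylbenzoate
Product: 14 [(3R)-3-acetoxy-7-hydroxy-5-methoxy-1-oxo-1,3-dihydroisobenzofuran-6-yl]methyl 2-hydroxy-4-methoxy-3,6-dimethylbenzoate
Conditions: immobilised Burkholderia cepacia lipase, vinyl acetate, 2-pyridone (10 mol %), toluene, 45 °C
Reagents that add atoms: vinyl acetate, C=COC(C)=O
Why: Lipase-catalysed dynamic kinetic resolution by irreversible transesterification, known for gamma-hydroxybutenolide-type lactols, in which the enantiomers of 13 interconvert through the achiral formyl acid (ring–chain tautomerism, sped up by the neutral bifunctional proton shuttle 2-pyridone), the enzyme should acetylate the enantiomer that puts the aryl ring in its large pocket and O2 in the medium one, which by the empirical size rule for secondary alcohols (same spatial sense as (R)-indan-1-ol) is the (R)-lactol, and the acylal 14 can no longer open, so C3 is fixed as (R) while the chelated phenols and the hindered benzoate are left alone.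

Step 9
Reactants: 14 [(3R)-3-acetoxy-7-hydroxy-5-methoxy-1-oxo-1,3-dihydroisobenzofuran-6-yl]methyl 2-hydroxy-4-methoxy-3,6-dimethylbenzoate
Product: 15 [(3R)-3,7-dihydroxy-5-methoxy-1-oxo-1,3-dihydroisobenzofuran-6-yl]methyl 2-hydroxy-4-methoxy-3,6-dimethylbenzoate (CNP0398000.1)
Conditions: immobilised Burkholderia cepacia lipase, n-BuOH, MTBE, 0–5 °C; filtration, cold concentration, crystallisation from MTBE–heptane
Reagents that add atoms: none
Why: Lipase-catalysed alcoholysis (transesterification to n-butanol) of the same enantiomer that the enzyme formed, in which the serine attacks the acetyl carbonyl and the departing lactol oxygen is protonated by the catalytic histidine, so the C3–O bond is never broken, no ring-opening lactolate anion is released, C3 stays (R), any trace of (S)-acetate is left behind, and the cold, additive-free, weakly polar medium with prompt crystallisation should keep tautomerisation slow.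

**Compound list**
1 | dimethyl 3-oxopentanedioate | COC(=O)CC(=O)CC(=O)OC | starting material
2 | 1,1-dimethoxypropan-2-one | CC(=O)C(OC)OC | starting material
3 | dimethyl 2-(1,1-dimethoxypropan-2-ylidene)-3-oxopentanedioate (alkene isomers, not isolated) | COC(=O)CC(=O)C(C(=O)OC)=C(C)C(OC)OC | intermediate
4 | methyl 2-(dimethoxymethyl)-4,6-dihydroxybenzoate | COC(=O)c1c(O)cc(O)cc1C(OC)OC | intermediate
5 | methyl 2-(dimethoxymethyl)-6-hydroxy-4-methoxybenzoate | COC(=O)c1c(O)cc(OC)cc1C(OC)OC | intermediate
6 | methyl 7-(dimethoxymethyl)-5-methoxy-2-phenyl-4H-1,3,2-benzodioxaborinine-8-carboxylate (not isolated) | COC(=O)c1c(C(OC)OC)cc(OC)c2COB(c3ccccc3)Oc12 | intermediate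
7 | methyl 6-(dimethoxymethyl)-2-hydroxy-3-(hydroxymethyl)-4-methoxybenzoate | COC(=O)c1c(O)c(CO)c(OC)cc1C(OC)OC | intermediate
8 | methyl 2,4-dihydroxy-3,6-dimethylbenzoate | COC(=O)c1c(C)cc(O)c(C)c1O | starting material
9 | methyl 2-hydroxy-4-methoxy-3,6-dimethylbenzoate | COC(=O)c1c(C)cc(OC)c(C)c1O | intermediate
10 | 2-hydroxy-4-methoxy-3,6-dimethylbenzoic acid | Cc1cc(OC)c(C)c(O)c1C(=O)O | intermediate
11 | [4-(dimethoxymethyl)-2-hydroxy-6-methoxy-3-(methoxycarbonyl)phenyl]methyl 2-hydroxy-4-methoxy-3,6-dimethylbenzoate | COc1cc(C)c(C(=O)OCc2c(OC)cc(C(OC)OC)c(C(=O)OC)c2O)c(O)c1C | intermediate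
12 | [4-formyl-2-hydroxy-6-methoxy-3-(methoxycarbonyl)phenyl]methyl 2-hydroxy-4-methoxy-3,6-dimethylbenzoate (not isolated) | COc1cc(C)c(C(=O)OCc2c(OC)cc(C=O)c(C(=O)OC)c2O)c(O)c1C | intermediate
13 | racemic [3,7-dihydroxy-5-methoxy-1-oxo-1,3-dihydroisobenzofuran-6-yl]methyl 2-hydroxy-4-methoxy-3,6-dimethylbenzoate | COc1cc(C)c(C(=O)OCc2c(OC)cc3c(c2O)C(=O)OC3O)c(O)c1C | intermediate
14 | [(3R)-3-acetoxy-7-hydroxy-5-methoxy-1-oxo-1,3-dihydroisobenzofuran-6-yl]methyl 2-hydroxy-4-methoxy-3,6-dimethylbenzoate | COc1cc(C)c(C(=O)OCc2c(OC)cc3c(c2O)C(=O)O[C@H]3OC(C)=O)c(O)c1C | intermediate
15 | [(3R)-3,7-dihydroxy-5-methoxy-1-oxo-1,3-dihydroisobenzofuran-6-yl]methyl 2-hydroxy-4-methoxy-3,6-dimethylbenzoate | COc1cc(C)c(C(=O)OCc2c(OC)cc3c(c2O)C(=O)O[C@H]3O)c(O)c1C | target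

Total steps: 9. Longest linear sequence: 7 steps (1, 2, 3, 6, 7, 8, 9) from 1 and 2; steps 4 and 5 form the two-step ring A branch.

**Steps most likely to fail**

Step 1 (crossed cyclocondensation).
- Risk: self-condensation of the diester or a double condensation may outrun the crossed Knoevenagel stage. The Lewis acid may ionise the acetal. The ring closure may stall because enolisation at C6 takes away the electrophilicity of the C5 ester.
- Fallback: known polyketide-type assembly, setting out from 2 and coming back at 4.
- Ketone 2 is carbomethoxylated at its methyl group (NaH, dimethyl carbonate, THF, reflux) to give methyl 4,4-dimethoxy-3-oxobutanoate F1.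
- The dianion of methyl acetoacetate (NaH, then n-BuLi, THF, 0 °C) then attacks the ester carbon of the sodium enolate of F1 through its terminal carbon. This is the same dianion acylation by which methyl acetoacetate is known to self-condense to methyl orsellinate. It gives methyl 8,8-dimethoxy-3,5,7-trioxooctanoate F2.
- At pH 8–9, F2 undergoes the biomimetic aldol condensation of its C2 with the activated C7 ketone and aromatises to 4. Ring B is thus closed at C7a–C3a after C5–C6 has been made.

Step 9 (release of the free lactol).
- Risk: epimerisation at C3 by ring–chain tautomerism during the hours that the enzymatic alcoholysis needs, or uncatalysed solvolysis at C3.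
- Fallback: no covalent derivative at all (F0: no new compound), setting out from 13 and coming back at 15.
- Racemic 13 is resolved directly by preparative chromatography on a polysaccharide chiral stationary phase with a neutral eluent below 0 °C. Contact time is then minutes instead of hours.
- The (R)-fraction is concentrated cold and crystallised at once. The other fraction is re-equilibrated by gentle warming with 2-pyridone and recycled.

Step 8 (enzymatic dynamic kinetic acetylation).
- Risk: refusal of the bulky substrate by the enzyme, weak discrimination between the flat aryl ring and the lactone oxygen, the opposite sense of selection, or racemisation too slow to keep the resolution dynamic.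
- Fallback: small-molecule stereocontrol (F0: no new compound), setting out from 13 and coming back at 14.
- This is acylative dynamic kinetic resolution with a chiral isothiourea Lewis base, 2-phenyl-2,3-dihydroimidazo[2,1-b]benzothiazole (benzotetramisole), and Ac2O in toluene at 0 °C. The reaction type is established for 3-hydroxyphthalides.
- The acetate counter-ion of the acylammonium salt serves as the base that equilibrates the lactol.
- Both catalyst enantiomers are available, so the one leading to the (R)-acetate can be chosen.

**Further compounds**
F1 | step 1 | methyl 4,4-dimethoxy-3-oxobutanoate | COC(OC)C(=O)CC(=O)OC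
F2 | step 1 | methyl 8,8-dimethoxy-3,5,7-trioxooctanoate | COC(OC)C(=O)CC(=O)CC(=O)CC(=O)OC
F0 | step 9 | none | none
F0 | step 8 | none | none
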